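Remark on the chemistry (assumption): 3-chloro-3-methylbut-1-yne and both antipodes of the tert-leucine-derived diamine H2NCH(t-Bu)CH2NEt2 are taken as purchasable or one-step reagents, and the (S)-diamine is assumed to be the antipode whose ammonium arm reaches the Si face of C3; if the sense were the opposite, the (R)-diamine would be used with nothing else changed.

## Structural features

The target is an isoflavan: a chroman (benzo ring A fused to dihydropyran ring C) that carries ring B at C3. Ring B is fused across C2′–C3′ to a 2,2-dimethylpyran (ring D), with the pyran oxygen on C2′ and a free hydroxyl on C4′. Ring A is pentasubstituted: O1 on C8a, the C4 methylene on C4a, methoxy on C5, prenyl on C6 and hydroxyl on C7, so only C8 carries hydrogen. C3 is the only stereocentre (R; priorities C2 > C1′ > C4 > H); it is benzylic to ring B, lies between two methylenes with no neighbouring stereocentre to relay from, and is configurationally labile only while C2 or C4 is a carbonyl. The fragile groups are the prenyl double bond flanked by two ring-A oxygens (acid closes it onto a free phenol; it is also open to epoxidation and hydrogenation), the styrene-like double bond of ring D, and the three electron-rich phenols. The real difficulties are three questions of position and one of configuration: which ring-A carbon becomes C4a and which oxygen is methylated, on which side ring D is fused, and how to set C3 in a molecule that tolerates neither hydrogenation nor strong acid. The key step exploits the fact that O1 lies para to the prenyl-bearing C6: in a 3,5-dioxygenated 4-prenylphenol the two CH carbons ortho to the hydroxyl are equivalent, so either may become C4a while the hydroxyl becomes O1 and C3 is created next to a transient aldehyde at C2.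

## Logic of the disconnections

26 ⇒ 25. Cut: the O–Si bonds at O7 and O4′. Both phenols are carried as identical bulky silyl ethers so that one fluoride treatment ends the synthesis, which reduces the last problem to placing one methyl group. The forward step must be neither acidic nor oxidising.

25 ⇒ 24. Cut: O5–CH3. The methyl group goes on when O5 is the only free hydroxyl, so the step needs no selectivity of its own. It demands an O-methylation that reaches a phenol flanked by C4 and the prenyl group without loosening the silyl ethers.

24 ⇒ 23. Cut: O7–Si. O7 has one ortho substituent and O5 has two, which a bulky silyl group can tell apart. The gain is a precursor in which O5 and O7 are alike, as a symmetrical ring-A building block delivers them. The demand is high site selectivity in a silylation.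

23 ⇒ 21 (through 22). Cut: the two aryl O–CH2 acetal bonds. O5 and O7 must be identical, ether-type and inert through the key step, and the same acetals direct the metalation in the fragment synthesis. The demand is an acetal cleavage without free protic acid, because the prenyl group sits between the two phenols that are set free.

21 ⇒ 20. Cut: O1–C2. Ring C opens to a phenol and a primary alcohol, the reduced form of a lactol. The forward step is a dehydrative etherification under neutral conditions that must not involve C3.

20 ⇒ 7 + 17 (through 18 and 19). Cut: C4–C4a, the C3–H bond and, at the stage of 19, O1–C2. This is the strategic cut: it divides the molecule into two halves of similar size, removes the stereocentre and ring C together, and leaves a ring-A partner whose two reactive carbons are equivalent. The forward step must control the face of a protonation, favour C- over O-alkylation, stop after one addition, and keep the alpha-aryl aldehyde masked until it is reduced.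

17 ⇒ 15 (through 16). Cut: the C=CH2 bond. The methylene is added last because the enal is the least stable compound of the fragment. The demand is a mild Mannich–elimination and immediate use of the product.

15 ⇒ 14 ⇒ 13. Cut: the bond between the benzylic carbon and the formyl carbon. This leads back to an aromatic aldehyde whose formyl group both comes with the cheap starting arene and blocks one ortho position in the ring-D construction. The demand is an enol ether hydrolysis mild enough for ring D and the aryl silyl ether.

13 ⇒ 11 (through 12). Cut: the bond between C3′ and the vinylic carbon of ring D (the O–C bond of ring D is broken and re-formed in the forward cascade). Only one ortho carbon next to O2′ is free, so the fusion of ring D is unambiguous. Heat is the only reagent.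

11 ⇒ 9 + 10, and 9 ⇒ 8. Cut: O2′–C(CH3)2 and O4′–Si. The usual order of events on 8 would put the propargyl group on the more reactive O4′ and fuse ring D the wrong way round; silylating O4′ first reserves the hydrogen-bonded O2′ for the propargyl group. A tertiary propargylic alcohol cannot etherify a phenol directly, so the chloride 10 is used. The demand is an etherification of a hindered, hydrogen-bonded phenol with a tertiary electrophile.

7 ⇒ 5 (through 6). Cut: the C–O bond of the phenol, back to C–H. The C–H para to the prenyl group is the only ring C–H of 5 without an ortho neighbour, so the symmetrical phenol is reached without statistical protection of a 1,3,5-triol. The forward oxidation must not touch the prenyl double bond.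

5 ⇒ 2 + 3 (through 4), and 2 ⇒ 1. Cut: the aryl–CH2 bond of the prenyl group and the two O–CH2 acetal bonds. The position between two acetal oxygens is the most acidic in the ring, so the prenyl group is placed by directed metalation on a fully and symmetrically protected diol. The demand is alkylation at the primary carbon of the allylic bromide (SN2, not SN2′).

## Other disconnections considered

Alternative 1: The cut runs through C3–C4 and the acyl O1–C2 bond of a chroman-2-one.
- Forward step: a chiral triazolylidene carbene would convert the activated ring-B ester A3 into a catalyst-bound enolate, while base expels sulfinate from the ring-A benzylic sulfone A2 to release the ortho-quinone methide A4. Conjugate addition to the methylidene carbon and lactonisation would give lactone A1.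
- In its favour: C3 is created in a C–C bond-forming event on a catalyst-bound enolate, which is on firmer ground than an enantioselective protonation; on this point the alternative is the better plan. O5 already carries its methyl group, so the end game after A1 is shorter (lactone reduction, ring closure, acetal removal); here too it is the better.
- Against it: A2 is an unsymmetrical pentasubstituted arene, so the questions of which carbon is C4a and which oxygen is O5 are moved into a long fragment synthesis that the symmetrical 7 avoids. A4 has no substituent on its methylidene carbon and would be short-lived and prone to self-addition. C3–H of A1 lies between an aryl group and a lactone carbonyl in a basic medium, so the configuration is exposed just after it is made, whereas 19 masks the corresponding carbonyl.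
- Comparison: both plans are convergent and join the same two ring systems. The alternative has the more dependable stereo-determining step but the less stable product. Its saving after the key step is expected to be outweighed by the regiocontrolled preparation of A2.

Alternative 2: Ring B itself is cut, at C1′–C6′ and C3′–C4′, back to the ring-C ketone A6 and methyl acrylate A7.
- Forward step: KOt-Bu would add the more substituted enolate of A6 to A7 and close the methyl ketone onto the ester in the same pot, giving dione A5. Dehydrogenation would give resorcinol A8, on which ring D still has to be built.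
- In its favour: no sensitive 2-arylacrolein is handled and the reagents are cheap. C3 is neither benzylic nor alpha to a carbonyl during the key step, so it cannot epimerise; on configurational safety the alternative is the better.
- Against it: the key step builds no stereocentre of the target, so C3 must come from an earlier asymmetric step on A6. The Michael addition must go through the more hindered, beta-branched enolate and stop after one addition. Aromatisation of A5 needs an oxidant (I2, Pd/C or Hg(OAc)2) in the presence of the prenyl double bond. The pyran annulation on A8 can engage O2′/C3′, O4′/C3′ or O4′/C5′, a question the chosen plan settles in steps 4–6. Ring A is again unsymmetrical.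
- Comparison: this is the most linear of the four plans and is expected to be the longest.

Alternative 3: Four bonds of ring A are cut (C8–C8a, C5–C6, C7–C8 and C4a–C5), leading to the ring-C diazo ketone A10 and the prenyl-substituted siloxyalkyne A11.
- Forward step: irradiation of A10 would trigger a Wolff rearrangement, and a cascade of [2+2] addition to A11, four-electron ring opening and six-electron ring closure would grow ring A on ring C and give phenol A9.
- In its favour: every ring-A substituent is placed by the mechanism, and O5 emerges free while O7 emerges silylated. The O5/O7 differentiation that costs the chosen plan steps 12 and 13 comes for nothing; here the alternative is clearly the better. C3 is remote from all reacting centres, which is at least the equal of the lactol protection in the chosen plan.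
- Against it: A10 is an enantioenriched 3-aryl-3,4-dihydro-2H-pyran carrying a diazo ketone, so the stereochemical problem is moved into a multistep fragment synthesis and not solved. A11 needs its own preparation. The photolysis must spare an aryl propargyl ether and an electron-rich enol ether, and ring D still has to be closed thermally afterwards.
- Comparison: it is the least convergent plan (ring C, then ring A, then ring D). It is the most elegant for ring A but leaves C3 to other chemistry, and it is expected to be longer than the chosen plan.

Key step: step 10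

## Route

Step 1
Reactants: 1 resorcinol
Product: 2 1,3-bis(methoxymethoxy)benzene
Conditions: MOMCl, i-Pr2NEt, CH2Cl2, 0 °C → rt
Reagents that add atoms: chloromethyl methyl ether, COCCl
Why: Williamson-type O-alkylation of both phenols with an activated chloromethyl ether; the substrate is symmetrical and is driven to full protection, so no statistical mixture arises, and the acetal oxygens are the directing groups of step 2.

Step 2
Reactants: 2 1,3-bis(methoxymethoxy)benzene; 3 1-bromo-3-methylbut-2-ene (prenyl bromide)
Product: 5 1,3-bis(methoxymethoxy)-2-(3-methylbut-2-en-1-yl)benzene, via aryllithium 4 (not isolated)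
Conditions: n-BuLi, THF, 0 °C → rt; CuBr·SMe2, −40 °C; then 3, −40 °C → rt
Reagents that add atoms: n-butyllithium, [Li]CCCC (the lithium of 4; no atom of it remains in 5)
Why: Directed ortho-metalation: the C–H between the two acetal oxygens is the most acidic and doubly chelated, so lithiation should be confined to that carbon; transmetalation to copper and attack on the unhindered primary terminus of the allylic bromide should give the linear prenyl group and not the SN2′ isomer.

Step 3
Reactants: 5 1,3-bis(methoxymethoxy)-2-(3-methylbut-2-en-1-yl)benzene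
Product: 7 3,5-bis(methoxymethoxy)-4-(3-methylbut-2-en-1-yl)phenol, via pinacol boronate 6 (not isolated)
Conditions: [Ir(OMe)(cod)]2 (1.5 mol %), 4,4′-di-tert-butyl-2,2′-bipyridine (3 mol %), B2pin2 (0.6 equiv), THF, 60 °C; then aq. H2O2, NaOH, 0 °C
Reagents that add atoms: bis(pinacolato)diboron, CC1(C)OB(OC1(C)C)B1OC(C)(C)C(C)(C)O1 (the boryl group of 6); hydrogen peroxide, OO (the phenol oxygen of 7)
Why: Iridium-catalysed aromatic C–H borylation is governed by sterics, and the only ring C–H of 5 without an ortho substituent is the one para to the prenyl group; alkaline peroxide then oxidises the C–B bond (1,2-aryl shift from boron to oxygen) and is chosen over a dioxirane-forming oxidant so that the trisubstituted alkene is not epoxidised.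

Step 4
Reactants: 8 2,4-dihydroxybenzaldehyde
Product: 9 2-hydroxy-4-(triisopropylsilyloxy)benzaldehyde
Conditions: TIPSCl (1.05 equiv), imidazole, CH2Cl2, 0 °C
Reagents that add atoms: triisopropylsilyl chloride, CC(C)[Si](Cl)(C(C)C)C(C)C
Why: Selective O-silylation: the 4-hydroxyl is the more acidic and is free, whereas the 2-hydroxyl is held in a hydrogen bond to the formyl oxygen, so the bulky silyl chloride should take O4 only and leave O2, the future pyran oxygen, for step 5.

Step 5
Reactants: 9 2-hydroxy-4-(triisopropylsilyloxy)benzaldehyde; 10 3-chloro-3-methylbut-1-yne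
Product: 11 2-[(2-methylbut-3-yn-2-yl)oxy]-4-(triisopropylsilyloxy)benzaldehyde
Conditions: CuCl2·2H2O (1 mol %), DBU, MeCN, 0 °C → rt
Reagents that add atoms: none
Why: Copper-catalysed propargylic etherification: the copper acetylide of the tertiary chloride ionises to an allenylidene-type electrophile that the phenoxide captures at the tertiary carbon, a reaction that tolerates hindered and electron-poor phenols where direct SN2 displacement is impossible.

Step 6
Reactants: 11 2-[(2-methylbut-3-yn-2-yl)oxy]-4-(triisopropylsilyloxy)benzaldehyde
Product: 13 2,2-dimethyl-5-(triisopropylsilyloxy)-2H-chromene-8-carbaldehyde, via allenylphenol 12 (not isolated)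
Conditions: o-xylene, 140 °C
Reagents that add atoms: none
Why: Aryl propargyl ether Claisen rearrangement ([3,3]) to the only free ortho carbon, enolisation to 12, 1,5-hydrogen shift to an ortho-quinone methide and oxa-6π electrocyclisation; because the other ortho position carries the formyl group, the pyran can only be fused with its oxygen next to the formyl-bearing carbon, which is the arrangement of ring D in the target.

Step 7
Reactants: 13 2,2-dimethyl-5-(triisopropylsilyloxy)-2H-chromene-8-carbaldehyde
Product: 14 8-(2-methoxyethenyl)-2,2-dimethyl-5-(triisopropylsilyloxy)-2H-chromene (E/Z mixture)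
Conditions: MeOCH2PPh3Cl, KN(SiMe3)2, THF, 0 °C → rt
Reagents that add atoms: (methoxymethyl)triphenylphosphonium chloride, COC[P+](c1ccccc1)(c1ccccc1)c1ccccc1.[Cl-]
Why: Wittig olefination with the methoxymethylene ylide, the standard one-carbon homologation of an aromatic aldehyde; the double-bond geometry is irrelevant because both isomers hydrolyse to the same aldehyde.

Step 8
Reactants: 14 8-(2-methoxyethenyl)-2,2-dimethyl-5-(triisopropylsilyloxy)-2H-chromene
Product: 15 2-[2,2-dimethyl-5-(triisopropylsilyloxy)-2H-chromen-8-yl]acetaldehyde
Conditions: aq. HCl (2 M), THF, rt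
Reagents that add atoms: water, O
Why: Acid-catalysed enol ether hydrolysis (C-protonation to an oxocarbenium ion, hemiacetal, loss of methanol); dilute acid at room temperature should leave the aryl silyl ether and the chromene double bond alone, and the arylacetaldehyde is carried on crude because it self-condenses on standing.

Step 9
Reactants: 15 2-[2,2-dimethyl-5-(triisopropylsilyloxy)-2H-chromen-8-yl]acetaldehyde
Product: 17 2-[2,2-dimethyl-5-(triisopropylsilyloxy)-2H-chromen-8-yl]prop-2-enal, via Mannich base 16 (not isolated)
Conditions: Me2N=CH2 I (Eschenmoser's salt), Et3N, CH2Cl2, rt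
Reagents that add atoms: N,N-dimethylmethyleneiminium iodide, C=[N+](C)C.[I-]
Why: Mannich reaction of the enolisable arylacetaldehyde with the preformed iminium salt, then E1cB loss of dimethylamine from 16, driven by the acidity of the benzylic alpha-hydrogen; the 2-arylacrolein is kept cold and dilute and used without delay because such enals dimerise by hetero-Diels–Alder reaction.

Step 10
Reactants: 7 3,5-bis(methoxymethoxy)-4-(3-methylbut-2-en-1-yl)phenol; 17 2-[2,2-dimethyl-5-(triisopropylsilyloxy)-2H-chromen-8-yl]prop-2-enal
Product: 20 2-{(2R)-2-[2,2-dimethyl-5-(triisopropylsilyloxy)-2H-chromen-8-yl]-3-hydroxypropyl}-3,5-bis(methoxymethoxy)-4-(3-methylbut-2-en-1-yl)phenol, via hydroxy aldehyde 18 (not isolated), via lactol 19 (not isolated)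
Conditions: (S)-H2NCH(t-Bu)CH2NEt2·TfOH (20 mol %), 7 (1.3 equiv), CHCl3, 0 °C; then MeOH, NaBH4, 0 °C
Reagents that add atoms: none
Why: Proposed new method: the primary amine of the catalyst condenses with 17 to an iminium ion whose unsubstituted methylene is attacked by a carbon ortho to the hydroxyl of 7 (Friedel–Crafts-type conjugate addition, forming C4–C4a), rearomatisation leaves an enamine, the protonated tertiary-amine arm delivers the proton to C3, hydrolysis releases aldehyde 18, the neighbouring phenol adds to the carbonyl to give lactol 19, and NaBH4 reduces 19 through its open form to 20; the closest known reaction types are primary-amine-catalysed Friedel–Crafts additions of indoles to alpha-substituted acroleins that end in enantioselective enamine protonation, and amine-catalysed annulations of electron-rich phenols with enals to chroman-2-ols. The one ring formed (ring C, as the lactol) closes by 6-exo-trig addition of O1 to the C2 carbonyl. C3 is the only new controlled stereocentre and is set by the catalyst: the tert-butyl group fixes the enamine conformation and the intramolecular ammonium N–H must reach the Si face of C3 (priorities C2 > aryl > C4) to give R, while the anomeric carbon is formed as a mixture and is removed by the reduction. Site selectivity needs no control because the two ortho carbons of 7 are equivalent and the two other oxygens are blocked as acetals, so only the free hydroxyl can become O1. C- over O-alkylation is expected because oxa-Michael addition is reversible whereas the arene addition is not, and the excess of 7 limits a second addition at C8. Configurational integrity rests on the lactol, which keeps the alpha-aryl aldehyde masked from enol or enamine formation until hydride is added in the same flask.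

Step 11
Reactants: 20 2-{(2R)-2-[2,2-dimethyl-5-(triisopropylsilyloxy)-2H-chromen-8-yl]-3-hydroxypropyl}-3,5-bis(methoxymethoxy)-4-(3-methylbut-2-en-1-yl)phenol
Product: 21 (3R)-3-[2,2-dimethyl-5-(triisopropylsilyloxy)-2H-chromen-8-yl]-5,7-bis(methoxymethoxy)-6-(3-methylbut-2-en-1-yl)chromane
Conditions: PPh3, DIAD, THF, 0 °C → rt
Reagents that add atoms: none
Why: Intramolecular Mitsunobu etherification: the primary alcohol is activated as its alkoxyphosphonium ion and displaced by the only acidic hydroxyl, the phenol, in a 6-exo-tet closure of ring C; C3 is not a reacting centre and the neutral conditions leave it and the acetals untouched.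

Step 12
Reactants: 21 (3R)-3-[2,2-dimethyl-5-(triisopropylsilyloxy)-2H-chromen-8-yl]-5,7-bis(methoxymethoxy)-6-(3-methylbut-2-en-1-yl)chromane
Product: 23 (3R)-3-[2,2-dimethyl-5-(triisopropylsilyloxy)-2H-chromen-8-yl]-6-(3-methylbut-2-en-1-yl)chromane-5,7-diol, via bis(trimethylsilyl) ether 22 (not isolated)
Conditions: TMSOTf (4 equiv), 2,2′-bipyridyl (6 equiv), MeCN, 0 °C → rt; then H2O
Reagents that add atoms: trimethylsilyl triflate, C[Si](C)(C)OS(=O)(=O)C(F)(F)F (the silyl groups of 22; no atom of it remains in 23)
Why: Cleavage of aromatic methoxymethyl ethers by a silyl triflate buffered with 2,2′-bipyridyl: the acetal is activated at its methoxy oxygen, the aryloxy group ends as a trimethylsilyl ether, the methoxymethyl cation is held as a pyridinium salt, and water hydrolyses both; no free Brønsted acid is present, so the prenyl group should not cyclise onto the liberated phenols, and ring D and the triisopropylsilyl ether should survive.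

Step 13
Reactants: 23 (3R)-3-[2,2-dimethyl-5-(triisopropylsilyloxy)-2H-chromen-8-yl]-6-(3-methylbut-2-en-1-yl)chromane-5,7-diol
Product: 24 (3R)-3-[2,2-dimethyl-5-(triisopropylsilyloxy)-2H-chromen-8-yl]-6-(3-methylbut-2-en-1-yl)-7-(triisopropylsilyloxy)chroman-5-ol
Conditions: TIPSCl (1.1 equiv), imidazole, DMF, 0 °C → rt
Reagents that add atoms: triisopropylsilyl chloride, CC(C)[Si](Cl)(C(C)C)C(C)C
Why: Site-selective silylation controlled by sterics: O7 has one ortho substituent (the prenyl group) and O5 has two (the prenyl group and C4), and a triisopropylsilyl group is large enough that a 2,6-dialkylphenol should react far more slowly than a 2-alkylphenol.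

Step 14
Reactants: 24 (3R)-3-[2,2-dimethyl-5-(triisopropylsilyloxy)-2H-chromen-8-yl]-6-(3-methylbut-2-en-1-yl)-7-(triisopropylsilyloxy)chroman-5-ol
Product: 25 (3R)-3-[2,2-dimethyl-5-(triisopropylsilyloxy)-2H-chromen-8-yl]-5-methoxy-6-(3-methylbut-2-en-1-yl)-7-(triisopropylsilyloxy)chromane
Conditions: MeI, K2CO3, acetone, 45 °C
Reagents that add atoms: iodomethane, CI
Why: Williamson O-methylation of the one remaining phenol; the small electrophile reaches the hindered phenoxide, aryl triisopropylsilyl ethers are stable to K2CO3 in acetone, and silyl migration is not possible because O5 and O7 are meta to each other.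

Step 15
Reactants: 25 (3R)-3-[2,2-dimethyl-5-(triisopropylsilyloxy)-2H-chromen-8-yl]-5-methoxy-6-(3-methylbut-2-en-1-yl)-7-(triisopropylsilyloxy)chromane
Product: 26 (3R)-3-(5-hydroxy-2,2-dimethyl-2H-chromen-8-yl)-5-methoxy-6-(3-methylbut-2-en-1-yl)chroman-7-ol (CNP0119857.1)
Conditions: Bu4NF, AcOH, THF, 0 °C
Reagents that add atoms: none
Why: Fluoride-induced cleavage of both aryl silyl ethers in one operation, buffered with acetic acid so that the electron-rich phenoxides are protonated at once; no stereocentre or double bond is touched.

## Compound list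

1 | resorcinol | Oc1cccc(O)c1 | starting material
2 | 1,3-bis(methoxymethoxy)benzene | COCOc1cccc(OCOC)c1 | intermediate
3 | 1-bromo-3-methylbut-2-ene (prenyl bromide) | CC(C)=CCBr | starting material
4 | [2,6-bis(methoxymethoxy)phenyl]lithium (formed in the flask) | [Li]c1c(OCOC)cccc1OCOC | intermediate
5 | 1,3-bis(methoxymethoxy)-2-(3-methylbut-2-en-1-yl)benzene | COCOc1cccc(OCOC)c1CC=C(C)C | intermediate
6 | 2-[3,5-bis(methoxymethoxy)-4-(3-methylbut-2-en-1-yl)phenyl]-4,4,5,5-tetramethyl-1,3,2-dioxaborolane (formed in the flask) | COCOc1cc(B2OC(C)(C)C(C)(C)O2)cc(OCOC)c1CC=C(C)C | intermediate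
7 | 3,5-bis(methoxymethoxy)-4-(3-methylbut-2-en-1-yl)phenol | COCOc1cc(O)cc(OCOC)c1CC=C(C)C | intermediate
8 | 2,4-dihydroxybenzaldehyde | O=Cc1ccc(O)cc1O | starting material
9 | 2-hydroxy-4-(triisopropylsilyloxy)benzaldehyde | O=Cc1ccc(O[Si](C(C)C)(C(C)C)C(C)C)cc1O | intermediate
10 | 3-chloro-3-methylbut-1-yne | CC(C)(Cl)C#C | starting material
11 | 2-[(2-methylbut-3-yn-2-yl)oxy]-4-(triisopropylsilyloxy)benzaldehyde | O=Cc1ccc(O[Si](C(C)C)(C(C)C)C(C)C)cc1OC(C)(C)C#C | intermediate
12 | 2-hydroxy-3-(3-methylbuta-1,2-dien-1-yl)-4-(triisopropylsilyloxy)benzaldehyde (formed in the flask) | O=Cc1ccc(O[Si](C(C)C)(C(C)C)C(C)C)c(C=C=C(C)C)c1O | intermediate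
13 | 2,2-dimethyl-5-(triisopropylsilyloxy)-2H-chromene-8-carbaldehyde | O=Cc1ccc(O[Si](C(C)C)(C(C)C)C(C)C)c2c1OC(C)(C)C=C2 | intermediate
14 | 8-(2-methoxyethenyl)-2,2-dimethyl-5-(triisopropylsilyloxy)-2H-chromene (E/Z mixture) | COC=Cc1ccc(O[Si](C(C)C)(C(C)C)C(C)C)c2c1OC(C)(C)C=C2 | intermediate
15 | 2-[2,2-dimethyl-5-(triisopropylsilyloxy)-2H-chromen-8-yl]acetaldehyde | O=CCc1ccc(O[Si](C(C)C)(C(C)C)C(C)C)c2c1OC(C)(C)C=C2 | intermediate
16 | 3-(dimethylamino)-2-[2,2-dimethyl-5-(triisopropylsilyloxy)-2H-chromen-8-yl]propanal (racemic; formed in the flask) | CN(C)CC(C=O)c1ccc(O[Si](C(C)C)(C(C)C)C(C)C)c2c1OC(C)(C)C=C2 | intermediate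
17 | 2-[2,2-dimethyl-5-(triisopropylsilyloxy)-2H-chromen-8-yl]prop-2-enal | C=C(C=O)c1ccc(O[Si](C(C)C)(C(C)C)C(C)C)c2c1OC(C)(C)C=C2 | intermediate
18 | (2R)-2-[2,2-dimethyl-5-(triisopropylsilyloxy)-2H-chromen-8-yl]-3-[6-hydroxy-2,4-bis(methoxymethoxy)-3-(3-methylbut-2-en-1-yl)phenyl]propanal (formed in the flask) | O=C[C@H](Cc1c(O)cc(OCOC)c(CC=C(C)C)c1OCOC)c1ccc(O[Si](C(C)C)(C(C)C)C(C)C)c2c1OC(C)(C)C=C2 | intermediate
19 | (3R)-3-[2,2-dimethyl-5-(triisopropylsilyloxy)-2H-chromen-8-yl]-5,7-bis(methoxymethoxy)-6-(3-methylbut-2-en-1-yl)chroman-2-ol (both anomers; formed in the flask) | OC1Oc2cc(OCOC)c(CC=C(C)C)c(OCOC)c2C[C@@H]1c1ccc(O[Si](C(C)C)(C(C)C)C(C)C)c2c1OC(C)(C)C=C2 | intermediate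
20 | 2-{(2R)-2-[2,2-dimethyl-5-(triisopropylsilyloxy)-2H-chromen-8-yl]-3-hydroxypropyl}-3,5-bis(methoxymethoxy)-4-(3-methylbut-2-en-1-yl)phenol | OC[C@H](Cc1c(O)cc(OCOC)c(CC=C(C)C)c1OCOC)c1ccc(O[Si](C(C)C)(C(C)C)C(C)C)c2c1OC(C)(C)C=C2 | intermediate
21 | (3R)-3-[2,2-dimethyl-5-(triisopropylsilyloxy)-2H-chromen-8-yl]-5,7-bis(methoxymethoxy)-6-(3-methylbut-2-en-1-yl)chromane | COCOc1c(CC=C(C)C)c(OCOC)cc2c1C[C@H](c1ccc(O[Si](C(C)C)(C(C)C)C(C)C)c3c1OC(C)(C)C=C3)CO2 | intermediate
22 | (3R)-3-[2,2-dimethyl-5-(triisopropylsilyloxy)-2H-chromen-8-yl]-6-(3-methylbut-2-en-1-yl)-5,7-bis(trimethylsilyloxy)chromane (formed in the flask) | C[Si](C)(C)Oc1c(CC=C(C)C)c(O[Si](C)(C)C)cc2c1C[C@H](c1ccc(O[Si](C(C)C)(C(C)C)C(C)C)c3c1OC(C)(C)C=C3)CO2 | intermediate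
23 | (3R)-3-[2,2-dimethyl-5-(triisopropylsilyloxy)-2H-chromen-8-yl]-6-(3-methylbut-2-en-1-yl)chromane-5,7-diol | Oc1c(CC=C(C)C)c(O)cc2c1C[C@H](c1ccc(O[Si](C(C)C)(C(C)C)C(C)C)c3c1OC(C)(C)C=C3)CO2 | intermediate
24 | (3R)-3-[2,2-dimethyl-5-(triisopropylsilyloxy)-2H-chromen-8-yl]-6-(3-methylbut-2-en-1-yl)-7-(triisopropylsilyloxy)chroman-5-ol | Oc1c(CC=C(C)C)c(O[Si](C(C)C)(C(C)C)C(C)C)cc2c1C[C@H](c1ccc(O[Si](C(C)C)(C(C)C)C(C)C)c3c1OC(C)(C)C=C3)CO2 | intermediate
25 | (3R)-3-[2,2-dimethyl-5-(triisopropylsilyloxy)-2H-chromen-8-yl]-5-methoxy-6-(3-methylbut-2-en-1-yl)-7-(triisopropylsilyloxy)chromane | COc1c(CC=C(C)C)c(O[Si](C(C)C)(C(C)C)C(C)C)cc2c1C[C@H](c1ccc(O[Si](C(C)C)(C(C)C)C(C)C)c3c1OC(C)(C)C=C3)CO2 | intermediate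
26 | (3R)-3-(5-hydroxy-2,2-dimethyl-2H-chromen-8-yl)-5-methoxy-6-(3-methylbut-2-en-1-yl)chroman-7-ol (CNP0119857.1) | COc1c(CC=C(C)C)c(O)cc2c1C[C@H](c1ccc(O)c3c1OC(C)(C)C=C3)CO2 | target

## Step count and risk

Total step count: 15 (steps 1–3 for the ring-A fragment, steps 4–9 for the ring-B fragment, step 10 as the key step with its in-flask reduction, steps 11–15 after it).
Longest linear sequence: 12 steps (8 to 26 through steps 4–15).

Least certain steps:

Step 10 (key step; proposed new method).
- What may go wrong: poor facial selectivity in the enamine protonation. The enamine can form as two double-bond isomers that present opposite faces to the ammonium arm. The very electron-rich 7 may also add to 17 without the catalyst, giving an enol that is protonated without control. The primary amine may re-form an enamine from 18 before it closes to 19, which would erode the enantiomeric purity. A second addition at C8 is a lesser concern.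
- Fallback (known chemistry: auxiliary-controlled enolate alkylation; sets out from 15 and 7, returns at 20): 15 is oxidised (NaClO2, NaH2PO4, 2-methylbut-2-ene) to the arylacetic acid F1, which is coupled (pivaloyl chloride, Et3N, LiCl, THF) with (4R)-4-benzyl-1,3-oxazolidin-2-one to the acyl oxazolidinone F2. In parallel 7 is ortho-formylated (MgCl2, Et3N, paraformaldehyde; the two ortho positions are equivalent) to the salicylaldehyde F3, O-allylated (allyl bromide, K2CO3) to the allyl ether F4, reduced (NaBH4) to the benzylic alcohol F5 and converted (CBr4, PPh3) into the benzylic bromide F6, which is used at once because it ionises easily. F2 is deprotonated with NaN(SiMe3)2 at −78 °C and alkylated by F6 on the face opposite the benzyl group, which for the (4R)-auxiliary should give the (2R)-configured alkylated imide F7. LiBH4 removes the auxiliary to give the primary alcohol F8, and Pd(PPh3)4 with morpholine removes the allyl group to give 20.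

Step 9.
- What may go wrong: aldol self-condensation of 15 under the amine base before the Mannich reaction, and oligomerisation or hetero-Diels–Alder dimerisation of 17 on concentration.
- Fallback (sets out from 15, returns at 17): the carbonyl is carried at the ester level, and the enal is made by a last mild oxidation of a storable allylic alcohol. 15 is oxidised to the arylacetic acid F1 (as in the fallback to step 10) and methylated (MeI, K2CO3) to the methyl arylacetate F9. Alpha-methylenation (paraformaldehyde, K2CO3, Bu4NI, toluene, 80 °C) gives the methyl 2-arylacrylate F10, i-Bu2AlH at −78 °C gives the 2-arylallyl alcohol F11, and MnO2 oxidises F11 to 17 immediately before step 10.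

Step 3.
- What may go wrong: hydroboration or positional isomerisation of the prenyl double bond by the iridium hydride and pinacolborane present during the borylation, or competing allylic C–H borylation.
- Fallback (sets out from 2, returns at 7): the order is changed so that no alkene is present during the borylation. 2 is borylated under the same conditions to the aryl boronate F12, which is not isolated, and oxidised (H2O2, NaOH) to the symmetrical phenol F13. Silylation (TIPSCl, imidazole) gives the silyl ether F14; lithiation between the two acetal oxygens gives the aryllithium F15, which is not isolated, and copper-mediated alkylation with 3 gives the prenylated silyl ether F16. Bu4NF then releases 7.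

Step 5.
- What may go wrong: slow etherification at the hindered, hydrogen-bonded hydroxyl, so that base-induced loss of the silyl group from O4 and elimination of hydrogen chloride from 10 compete.
- Fallback (sets out from 9, returns at 13, replaces steps 5 and 6): ring D is built by phenol–enal annulation. 9 is heated with 3-methylbut-2-enal and ethylenediammonium diacetate in toluene. Condensation at the carbon between the two oxygens, dehydration and oxa-6π closure through the only free hydroxyl (O2) should give 13 directly. No new isolated compound arises.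

Step 13.
- What may go wrong: incomplete discrimination between O7 and O5, giving silylation at both oxygens or at the wrong one.
- Fallback (sets out from 23, returns at 24): the discrimination is moved from a silylation to an ester cleavage, which is more sensitive to ortho substitution. 23 is acetylated (Ac2O, pyridine) to the diacetate F17. Brief methanolysis (catalytic K2CO3, MeOH, −20 °C) should remove the unhindered 7-acetate first and give the 5-acetate F18. Silylation of the free O7 gives the silyl ether acetate F19, and i-Bu2AlH at −78 °C removes the hindered acetate to give 24.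

## Further compounds

F1 | step 10 | 2-[2,2-dimethyl-5-(triisopropylsilyloxy)-2H-chromen-8-yl]acetic acid | OC(=O)Cc1ccc(O[Si](C(C)C)(C(C)C)C(C)C)c2c1OC(C)(C)C=C2
F2 | step 10 | (4R)-4-benzyl-3-{[2,2-dimethyl-5-(triisopropylsilyloxy)-2H-chromen-8-yl]acetyl}-1,3-oxazolidin-2-one | O=C(Cc1ccc(O[Si](C(C)C)(C(C)C)C(C)C)c2c1OC(C)(C)C=C2)N1[C@H](Cc2ccccc2)COC1=O
F3 | step 10 | 6-hydroxy-2,4-bis(methoxymethoxy)-3-(3-methylbut-2-en-1-yl)benzaldehyde | O=Cc1c(O)cc(OCOC)c(CC=C(C)C)c1OCOC
F4 | step 10 | 2,4-bis(methoxymethoxy)-3-(3-methylbut-2-en-1-yl)-6-(prop-2-en-1-yloxy)benzaldehyde | O=Cc1c(OCC=C)cc(OCOC)c(CC=C(C)C)c1OCOC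
F5 | step 10 | [2,4-bis(methoxymethoxy)-3-(3-methylbut-2-en-1-yl)-6-(prop-2-en-1-yloxy)phenyl]methanol | OCc1c(OCC=C)cc(OCOC)c(CC=C(C)C)c1OCOC
F6 | step 10 | 2-(bromomethyl)-3,5-bis(methoxymethoxy)-4-(3-methylbut-2-en-1-yl)-1-(prop-2-en-1-yloxy)benzene | BrCc1c(OCC=C)cc(OCOC)c(CC=C(C)C)c1OCOC
F7 | step 10 | (4R)-4-benzyl-3-{(2R)-3-[2,4-bis(methoxymethoxy)-3-(3-methylbut-2-en-1-yl)-6-(prop-2-en-1-yloxy)phenyl]-2-[2,2-dimethyl-5-(triisopropylsilyloxy)-2H-chromen-8-yl]propanoyl}-1,3-oxazolidin-2-one | O=C([C@H](Cc1c(OCC=C)cc(OCOC)c(CC=C(C)C)c1OCOC)c1ccc(O[Si](C(C)C)(C(C)C)C(C)C)c2c1OC(C)(C)C=C2)N1[C@H](Cc2ccccc2)COC1=O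
F8 | step 10 | (2R)-3-[2,4-bis(methoxymethoxy)-3-(3-methylbut-2-en-1-yl)-6-(prop-2-en-1-yloxy)phenyl]-2-[2,2-dimethyl-5-(triisopropylsilyloxy)-2H-chromen-8-yl]propan-1-ol | OC[C@H](Cc1c(OCC=C)cc(OCOC)c(CC=C(C)C)c1OCOC)c1ccc(O[Si](C(C)C)(C(C)C)C(C)C)c2c1OC(C)(C)C=C2
F9 | step 9 | methyl 2-[2,2-dimethyl-5-(triisopropylsilyloxy)-2H-chromen-8-yl]acetate | COC(=O)Cc1ccc(O[Si](C(C)C)(C(C)C)C(C)C)c2c1OC(C)(C)C=C2
F10 | step 9 | methyl 2-[2,2-dimethyl-5-(triisopropylsilyloxy)-2H-chromen-8-yl]prop-2-enoate | COC(=O)C(=C)c1ccc(O[Si](C(C)C)(C(C)C)C(C)C)c2c1OC(C)(C)C=C2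
F11 | step 9 | 2-[2,2-dimethyl-5-(triisopropylsilyloxy)-2H-chromen-8-yl]prop-2-en-1-ol | OCC(=C)c1ccc(O[Si](C(C)C)(C(C)C)C(C)C)c2c1OC(C)(C)C=C2
F12 | step 3 | 2-[3,5-bis(methoxymethoxy)phenyl]-4,4,5,5-tetramethyl-1,3,2-dioxaborolane | COCOc1cc(B2OC(C)(C)C(C)(C)O2)cc(OCOC)c1
F13 | step 3 | 3,5-bis(methoxymethoxy)phenol | COCOc1cc(O)cc(OCOC)c1
F14 | step 3 | [3,5-bis(methoxymethoxy)phenoxy]triisopropylsilane | COCOc1cc(O[Si](C(C)C)(C(C)C)C(C)C)cc(OCOC)c1
F15 | step 3 | [2,6-bis(methoxymethoxy)-4-(triisopropylsilyloxy)phenyl]lithium | [Li]c1c(OCOC)cc(O[Si](C(C)C)(C(C)C)C(C)C)cc1OCOC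
F16 | step 3 | [3,5-bis(methoxymethoxy)-4-(3-methylbut-2-en-1-yl)phenoxy]triisopropylsilane | COCOc1cc(O[Si](C(C)C)(C(C)C)C(C)C)cc(OCOC)c1CC=C(C)C
F0 | step 5 | none | none
F17 | step 13 | (3R)-3-[2,2-dimethyl-5-(triisopropylsilyloxy)-2H-chromen-8-yl]-6-(3-methylbut-2-en-1-yl)chromane-5,7-diyl diacetate | CC(=O)Oc1c(CC=C(C)C)c(OC(C)=O)cc2c1C[C@H](c1ccc(O[Si](C(C)C)(C(C)C)C(C)C)c3c1OC(C)(C)C=C3)CO2
F18 | step 13 | (3R)-3-[2,2-dimethyl-5-(triisopropylsilyloxy)-2H-chromen-8-yl]-7-hydroxy-6-(3-methylbut-2-en-1-yl)chroman-5-yl acetate | CC(=O)Oc1c(CC=C(C)C)c(O)cc2c1C[C@H](c1ccc(O[Si](C(C)C)(C(C)C)C(C)C)c3c1OC(C)(C)C=C3)CO2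
F19 | step 13 | (3R)-3-[2,2-dimethyl-5-(triisopropylsilyloxy)-2H-chromen-8-yl]-6-(3-methylbut-2-en-1-yl)-7-(triisopropylsilyloxy)chroman-5-yl acetate | CC(=O)Oc1c(CC=C(C)C)c(O[Si](C(C)C)(C(C)C)C(C)C)cc2c1C[C@H](c1ccc(O[Si](C(C)C)(C(C)C)C(C)C)c3c1OC(C)(C)C=C3)CO2
A1 | alternative 1 | (3R)-3-[5-(methoxymethoxy)-2,2-dimethyl-2H-chromen-8-yl]-5-methoxy-7-(methoxymethoxy)-6-(3-methylbut-2-en-1-yl)chroman-2-one | COc1c(CC=C(C)C)c(OCOC)cc2c1C[C@H](c1ccc(OCOC)c3c1OC(C)(C)C=C3)C(=O)O2
A2 | alternative 1 | 3-methoxy-5-(methoxymethoxy)-4-(3-methylbut-2-en-1-yl)-2-[(4-methylphenylsulfonyl)methyl]phenol | COc1c(CC=C(C)C)c(OCOC)cc(O)c1CS(=O)(=O)c1ccc(C)cc1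
A3 | alternative 1 | 4-nitrophenyl 2-[5-(methoxymethoxy)-2,2-dimethyl-2H-chromen-8-yl]acetate | O=C(Cc1ccc(OCOC)c2c1OC(C)(C)C=C2)Oc1ccc([N+](=O)[O-])cc1
A4 | alternative 1 | 5-methoxy-3-(methoxymethoxy)-6-methylidene-4-(3-methylbut-2-en-1-yl)cyclohexa-2,4-dien-1-one | C=C1C(OC)=C(CC=C(C)C)C(OCOC)=CC1=O
A5 | alternative 2 | 4-[(3R)-5-methoxy-7-(methoxymethoxy)-6-(3-methylbut-2-en-1-yl)chroman-3-yl]cyclohexane-1,3-dione (epimers at the dione ring carbon) | COc1c(CC=C(C)C)c(OCOC)cc2c1C[C@H](C1CCC(=O)CC1=O)CO2
A6 | alternative 2 | 1-[(3R)-5-methoxy-7-(methoxymethoxy)-6-(3-methylbut-2-en-1-yl)chroman-3-yl]propan-2-one | COc1c(CC=C(C)C)c(OCOC)cc2c1C[C@H](CC(C)=O)CO2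
A7 | alternative 2 | methyl acrylate | C=CC(=O)OC
A8 | alternative 2 | 4-[(3R)-5-methoxy-7-(methoxymethoxy)-6-(3-methylbut-2-en-1-yl)chroman-3-yl]benzene-1,3-diol | COc1c(CC=C(C)C)c(OCOC)cc2c1C[C@H](c1ccc(O)cc1O)CO2
A9 | alternative 3 | (3R)-3-{2-[(2-methylbut-3-yn-2-yl)oxy]-4-(triisopropylsilyloxy)phenyl}-6-(3-methylbut-2-en-1-yl)-7-(triisopropylsilyloxy)chroman-5-ol | Oc1c(CC=C(C)C)c(O[Si](C(C)C)(C(C)C)C(C)C)cc2c1C[C@H](c1ccc(O[Si](C(C)C)(C(C)C)C(C)C)cc1OC(C)(C)C#C)CO2
A10 | alternative 3 | 2-diazo-1-[(3R)-3-{2-[(2-methylbut-3-yn-2-yl)oxy]-4-(triisopropylsilyloxy)phenyl}-3,4-dihydro-2H-pyran-6-yl]ethan-1-one | [N-]=[N+]=CC(=O)C1=CC[C@H](c2ccc(O[Si](C(C)C)(C(C)C)C(C)C)cc2OC(C)(C)C#C)CO1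
A11 | alternative 3 | triisopropyl[(5-methylhex-4-en-1-yn-1-yl)oxy]silane | CC(C)=CCC#CO[Si](C(C)C)(C(C)C)C(C)C
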